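**Retrosynthetic overview**

1. The pyran ring is formed last: a 2-formyl vinylogous acid closes by 6-endo cyclisation onto its C4≡C3 alkyne, and C1 comes from an amide-acetal formylation at C8a.
2. The carbocycle is formed first: C8–C8a closes by a vinylogous Dieckmann reaction of a γ-methyl chloro-enynone onto the lactone carbonyl of a lactic-acid-derived 1,3-dioxolan-4-one; the acetal leaves and O7 is acetylated in the same pot.
3. C3–C9 comes from a Sonogashira coupling of the terminal alkyne with a dienyl iodide made from (S)-2-methylbutan-1-ol (source of C13).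
4. C7–C6 and the C7 stereocentre come from a light-driven 1,3-acyl shift of the O-acyl enol ester of the (S)-lactic acid/pivalaldehyde dioxolanone, anti to the tert-butyl group.
5. The acyl unit (C6, C5–Cl, C4a, C8a, C4, C3) comes from ethyl 2-chloro-3-oxobutanoate through its enol triflate and ethynyltrimethylsilane.

Assumption: azaphilone numbering (C1, O2, C3, C4, C4a, C5, C6, C7, C8, C8a; side chain C9 to C13) is used for the target and for the atoms that end up in it; the target is then the (7S,13S) isomer.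

Note: the chloroalkene in 5 to 18 is drawn Z. Its geometry does not matter, because dienolate 19 is the same species from either isomer.

**Route**

Step 1
Reactants: 1 (S)-lactic acid; 2 pivalaldehyde
Product: 3 (2S,5S)-2-tert-butyl-5-methyl-1,3-dioxolan-4-one
Conditions: cat. TsOH·H2O, cat. H2SO4, pentane, reflux (Dean–Stark); recrystallise from Et2O/pentane, −78 °C
Reagents that add atoms: none
Why: Acid-catalysed acetalisation with water removal (Seebach self-regeneration-of-stereocentres template), in which the untouched lactate stereocentre steers the new acetal carbon to the cis (2S) configuration (about 96:4, upgraded by crystallisation).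

Step 2
Reactants: 4 ethyl 2-chloro-3-oxobutanoate
Product: 5 ethyl (2Z)-2-chloro-3-(trifluoromethylsulfonyloxy)but-2-enoate
Conditions: Tf2O, iPr2NEt, CH2Cl2, −78 → 0 °C
Reagents that add atoms: triflic anhydride, O=S(=O)(OS(=O)(=O)C(F)(F)F)C(F)(F)F
Why: Enol triflate formation by O-sulfonylation of the ammonium enolate of an acidic 2-chloro β-keto ester under non-chelating conditions.

Step 3
Reactants: 5 ethyl (2Z)-2-chloro-3-(trifluoromethylsulfonyloxy)but-2-enoate; 6 ethynyltrimethylsilane
Product: 8 (2Z)-2-chloro-3-methylpent-2-en-4-ynoic acid, via silylated enyne ester 7 (not isolated)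
Conditions: PdCl2(PPh3)2 (3 mol%), CuI (6 mol%), Et3N, THF, 23 °C; then LiOH, MeOH/H2O, 23 °C; then 1 M HCl
Reagents that add atoms: lithium hydroxide, [Li+].[OH-]
Why: Sonogashira coupling of the electron-poor vinyl triflate goes with retention and much faster than any reaction at the vinylic C–Cl bond, and LiOH then saponifies the ester and cleaves the C–Si bond in the same pot.

Step 4
Reactants: 8 (2Z)-2-chloro-3-methylpent-2-en-4-ynoic acid; 3 (2S,5S)-2-tert-butyl-5-methyl-1,3-dioxolan-4-one
Product: 11 (2S)-2-tert-butyl-5-methyl-1,3-dioxol-4-yl (2Z)-2-chloro-3-methylpent-2-en-4-ynoate, via acid chloride 9 (not isolated), via lithium enolate 10 (not isolated)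
Conditions: 8, (COCl)2, cat. DMF, CH2Cl2, 0 → 23 °C, evaporate; 3, LiN(iPr)2, THF/DMPU (9:1), −78 °C; then 9, −78 °C, 30 min; cold NaHCO3 work-up
Reagents that add atoms: none
Why: Enolate O-acylation, in which the hard acid chloride is expected to attack the oxygen of the fully substituted, DMPU-solvated lithium enolate; any C-acylated by-product is compound 12 itself with the same anti-to-tert-butyl sense and is simply carried along.

Step 5
Reactants: 11 (2S)-2-tert-butyl-5-methyl-1,3-dioxol-4-yl (2Z)-2-chloro-3-methylpent-2-en-4-ynoate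
Product: 12 (2S,5R)-2-tert-butyl-5-[(2Z)-2-chloro-3-methylpent-2-en-4-ynoyl]-5-methyl-1,3-dioxolan-4-one (chloroalkene Z drawn; the E isomer formed by photoisomerisation converges in step 9)
Conditions: hν (254 nm, low-pressure Hg lamp, quartz), degassed MeCN (5 mM), −40 °C, to about 70% conversion; recovered 11 recycled; minor 5S diastereomer removed by chromatography
Reagents that add atoms: none
Why: Proposed new method: a photo-Fries-type 1,3-acyl shift on the O-acyl enol ester of a Seebach dioxolanone, in which excitation homolyses the O–acyl bond and the caged pair of alkenoyl radical (which does not decarbonylate) and captodative 1,3-dioxolan-4-on-5-yl radical recombines at C5 on the face opposite the tert-butyl group, so that the lactate-derived acetal carbon sets the quaternary centre (5R here, C7 S in the target) as the C7–C6 bond forms; the closest known reaction types are the photo-Fries rearrangement of aryl and enol esters to β-dicarbonyl compounds and the trans-selective radical and enolate reactions of this dioxolanone template.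

Step 6
Reactants: 13 (S)-2-methylbutan-1-ol; 14 2-(triphenylphosphoranylidene)propanal
Product: 16 (2E,4S)-2,4-dimethylhex-2-enal, via (2S)-2-methylbutanal 15 (not isolated)
Conditions: TEMPO (1 mol%), KBr, NaOCl, NaHCO3, CH2Cl2/H2O, 0 °C; dried organic phase, then 14, PhMe, 80 °C
Reagents that add atoms: none
Why: Anelli TEMPO/bleach oxidation gives the aldehyde without base-mediated epimerisation, and the stabilised ylide then gives the E-enal in a Wittig olefination, so the bought C13 centre is only carried through.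

Step 7
Reactants: 16 (2E,4S)-2,4-dimethylhex-2-enal
Product: 17 (1E,3E,5S)-1-iodo-3,5-dimethylhepta-1,3-diene
Conditions: CrCl2 (6 equiv), CHI3 (2 equiv), THF, 0 → 23 °C, dark
Reagents that add atoms: iodoform, IC(I)I
Why: Takai iodo-olefination through a geminal dichromium species gives the E-vinyl iodide without touching the trisubstituted alkene or C13.

Step 8
Reactants: 12 (2S,5R)-2-tert-butyl-5-[(2Z)-2-chloro-3-methylpent-2-en-4-ynoyl]-5-methyl-1,3-dioxolan-4-one; 17 (1E,3E,5S)-1-iodo-3,5-dimethylhepta-1,3-diene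
Product: 18 (2S,5R)-2-tert-butyl-5-[(2Z,6E,8E,10S)-2-chloro-3,8,10-trimethyldodeca-2,6,8-trien-4-ynoyl]-5-methyl-1,3-dioxolan-4-one
Conditions: Pd(PPh3)4 (5 mol%), CuI (10 mol%), iPr2NEt, THF, 23 °C, dark
Reagents that add atoms: none
Why: Sonogashira coupling of the terminal alkyne with the vinyl iodide proceeds with retention of alkene geometry, the hindered tertiary amine does not open the acylal lactone, and the vinylic chloride is inert at 23 °C.

Step 9
Reactants: 18 (2S,5R)-2-tert-butyl-5-[(2Z,6E,8E,10S)-2-chloro-3,8,10-trimethyldodeca-2,6,8-trien-4-ynoyl]-5-methyl-1,3-dioxolan-4-one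
Product: 21 (1S)-3-chloro-4-[(3E,5E,7S)-5,7-dimethylnona-3,5-dien-1-yn-1-yl]-6-hydroxy-1-methyl-2-oxocyclohexa-3,5-dien-1-yl acetate, via lithium dienolate 19 (not isolated), via ring-closed dilithium salt 20 (not isolated)
Conditions: LiN(SiMe3)2 (2.3 equiv), THF, −78 → −40 °C; then Ac2O (1.05 equiv), −78 °C; then AcOH
Reagents that add atoms: acetic anhydride, CC(=O)OC(C)=O
Why: Vinylogous Dieckmann (intramolecular Claisen) condensation, in which the γ-deprotonated dienolate can reach the strongly electrophilic acylal carbonyl only through C8a (six-membered ring), collapse of the adduct expels pivalaldehyde and unveils the C7 alkoxide that takes the acetyl group as the most basic oxygen present, the quaternary C7 is not touched, and the C5 chlorine keeps the two arms of the vinylogous acid different so that tautomerism cannot racemise it.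

Step 10
Reactants: 21 (1S)-3-chloro-4-[(3E,5E,7S)-5,7-dimethylnona-3,5-dien-1-yn-1-yl]-6-hydroxy-1-methyl-2-oxocyclohexa-3,5-dien-1-yl acetate
Product: 24 7-epi-sclerotiorin, via aminomethylene dione 22 (not isolated), via formyl vinylogous acid 23 (not isolated)
Conditions: tBuOCH(NMe2)2 (1.5 equiv), CH2Cl2, 0 → 23 °C; then 1 M aq. HCl/THF, 23 °C; then KH2PO4/K2HPO4 buffer (pH 7), CuI (10 mol%), MeCN, 23 °C
Reagents that add atoms: tert-butoxybis(dimethylamino)methane, CC(C)(C)OC(N(C)C)N(C)C; water, O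
Why: Aminomethylenation of the only free nucleophilic carbon (C8a, since C5 carries chlorine) with Bredereck's reagent, acid hydrolysis of the enaminone to the 2-formyl vinylogous acid and copper-catalysed 6-endo-dig cycloisomerisation of the formyl oxygen onto the alkyne close the pyran ring without involving any stereocentre.

**Compound list**

1 | (S)-lactic acid | C[C@H](O)C(=O)O | starting material
2 | pivalaldehyde | CC(C)(C)C=O | starting material
3 | (2S,5S)-2-tert-butyl-5-methyl-1,3-dioxolan-4-one | C[C@@H]1O[C@H](C(C)(C)C)OC1=O | intermediate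
4 | ethyl 2-chloro-3-oxobutanoate (racemic, labile centre) | CCOC(=O)C(Cl)C(C)=O | starting material
5 | ethyl (2Z)-2-chloro-3-(trifluoromethylsulfonyloxy)but-2-enoate | CCOC(=O)/C(Cl)=C(\C)OS(=O)(=O)C(F)(F)F | intermediate
6 | ethynyltrimethylsilane | C#C[Si](C)(C)C | starting material
7 | ethyl (2Z)-2-chloro-3-methyl-5-(trimethylsilyl)pent-2-en-4-ynoate | CCOC(=O)/C(Cl)=C(\C)C#C[Si](C)(C)C | intermediate
8 | (2Z)-2-chloro-3-methylpent-2-en-4-ynoic acid | OC(=O)/C(Cl)=C(\C)C#C | intermediate
9 | (2Z)-2-chloro-3-methylpent-2-en-4-ynoyl chloride | ClC(=O)/C(Cl)=C(\C)C#C | intermediate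
10 | lithium (2S)-2-tert-butyl-5-methyl-1,3-dioxol-4-olate | [Li+].CC1=C([O-])O[C@@H](C(C)(C)C)O1 | intermediate
11 | (2S)-2-tert-butyl-5-methyl-1,3-dioxol-4-yl (2Z)-2-chloro-3-methylpent-2-en-4-ynoate | CC1=C(OC(=O)/C(Cl)=C(\C)C#C)O[C@@H](C(C)(C)C)O1 | intermediate
12 | (2S,5R)-2-tert-butyl-5-[(2Z)-2-chloro-3-methylpent-2-en-4-ynoyl]-5-methyl-1,3-dioxolan-4-one | C[C@]1(C(=O)/C(Cl)=C(\C)C#C)O[C@H](C(C)(C)C)OC1=O | intermediate
13 | (S)-2-methylbutan-1-ol | CC[C@H](C)CO | starting material
14 | 2-(triphenylphosphoranylidene)propanal | CC(C=O)=P(c1ccccc1)(c1ccccc1)c1ccccc1 | starting material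
15 | (2S)-2-methylbutanal | CC[C@H](C)C=O | intermediate
16 | (2E,4S)-2,4-dimethylhex-2-enal | CC[C@H](C)/C=C(C)/C=O | intermediate
17 | (1E,3E,5S)-1-iodo-3,5-dimethylhepta-1,3-diene | CC[C@H](C)/C=C(C)/C=C/I | intermediate
18 | (2S,5R)-2-tert-butyl-5-[(2Z,6E,8E,10S)-2-chloro-3,8,10-trimethyldodeca-2,6,8-trien-4-ynoyl]-5-methyl-1,3-dioxolan-4-one | C[C@]1(C(=O)/C(Cl)=C(\C)C#C/C=C/C(C)=C/[C@@H](C)CC)O[C@H](C(C)(C)C)OC1=O | intermediate
19 | lithium dienolate of 18 (γ-deprotonated at the 3-methyl group; enolate geometry not defined) | [Li+].C[C@]1(C([O-])=C(Cl)C(=C)C#C/C=C/C(C)=C/[C@@H](C)CC)O[C@H](C(C)(C)C)OC1=O | intermediate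
20 | dilithium (6S)-4-chloro-3-[(3E,5E,7S)-5,7-dimethylnona-3,5-dien-1-yn-1-yl]-6-methyl-5-oxocyclohexa-1,3-diene-1,6-diolate | [Li+].[Li+].[O-][C@@]1(C)C([O-])=CC(C#C/C=C/C(C)=C/[C@@H](C)CC)=C(Cl)C1=O | intermediate
21 | (1S)-3-chloro-4-[(3E,5E,7S)-5,7-dimethylnona-3,5-dien-1-yn-1-yl]-6-hydroxy-1-methyl-2-oxocyclohexa-3,5-dien-1-yl acetate | ClC1=C(C#C/C=C/C(C)=C/[C@@H](C)CC)C=C(O)[C@](C)(OC(C)=O)C1=O | intermediate
22 | (1S)-3-chloro-5-[(dimethylamino)methylidene]-4-[(3E,5E,7S)-5,7-dimethylnona-3,5-dien-1-yn-1-yl]-1-methyl-2,6-dioxocyclohex-3-en-1-yl acetate (aminomethylene geometry not defined) | CN(C)C=C1C(=O)[C@](C)(OC(C)=O)C(=O)C(Cl)=C1C#C/C=C/C(C)=C/[C@@H](C)CC | intermediate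
23 | (1S)-3-chloro-4-[(3E,5E,7S)-5,7-dimethylnona-3,5-dien-1-yn-1-yl]-5-formyl-6-hydroxy-1-methyl-2-oxocyclohexa-3,5-dien-1-yl acetate | O=CC1=C(O)[C@](C)(OC(C)=O)C(=O)C(Cl)=C1C#C/C=C/C(C)=C/[C@@H](C)CC | intermediate
24 | 7-epi-sclerotiorin, (7S)-5-chloro-3-[(1E,3E,5S)-3,5-dimethylhepta-1,3-dien-1-yl]-7-methyl-6,8-dioxo-7,8-dihydro-6H-isochromen-7-yl acetate | CC[C@H](C)/C=C(C)/C=C/C1=CC2=C(Cl)C(=O)[C@@](C)(OC(C)=O)C(=O)C2=CO1 | target

**Step count and risks**

Total step count: 10. Longest linear sequence: 7 steps (steps 2, 3, 4, 5, 8, 9, 10, from ethyl 2-chloro-3-oxobutanoate).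

The three steps most likely to fail are steps 5, 9 and 10.

Step 5 (the proposed new step) may suffer from radical escape from the solvent cage, secondary photolysis of 12, or lower facial selectivity than in the ground-state reactions of the template. The fallback uses known chemistry; it sets out from ester 7 (isolated by stopping step 3 before the LiOH stage) and dioxolanone 3, and comes back at 12. Ester 7 is reduced with iBu2AlH (CH2Cl2, −78 °C) to (2Z)-2-chloro-3-methyl-5-(trimethylsilyl)pent-2-en-4-yn-1-ol F1, which MnO2 (CH2Cl2, 23 °C) oxidises to (2Z)-2-chloro-3-methyl-5-(trimethylsilyl)pent-2-en-4-ynal F2. Lithium enolate 10 (from 3, LiN(iPr)2, THF, −78 °C) adds to F2 in an aldol reaction anti to the tert-butyl group to give (2S,5R)-2-tert-butyl-5-[(2Z)-2-chloro-1-hydroxy-3-methyl-5-(trimethylsilyl)pent-2-en-4-yn-1-yl]-5-methyl-1,3-dioxolan-4-one F3 as a mixture of carbinol epimers. Dess–Martin periodinane turns both epimers into (2S,5R)-2-tert-butyl-5-[(2Z)-2-chloro-3-methyl-5-(trimethylsilyl)pent-2-en-4-ynoyl]-5-methyl-1,3-dioxolan-4-one F4, and Bu4NF/AcOH (THF, 0 °C) removes the silyl group to give 12.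

Step 9 may fail through competing deprotonation elsewhere in the trienyne, attack on pivalaldehyde, or incomplete selectivity in the acetylation. The fallback separates acetal cleavage from ring closure; it sets out from 18 and comes back at dilithium salt 20 (then Ac2O and AcOH as in step 9 give 21). Acid methanolysis of the acylal (TsOH, MeOH, 23 °C) gives methyl (2R,4Z,8E,10E,12S)-4-chloro-2-hydroxy-2,5,10,12-tetramethyl-3-oxotetradeca-4,8,10-trien-6-ynoate F5. Its alkoxide/dienolate (LiN(SiMe3)2, 3.2 equiv, THF, −78 → 0 °C) closes onto the ordinary methyl ester in a classical Dieckmann reaction to give 20.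

Step 10 may fail because the liberated dimethylamine adds to the activated alkyne, or because the enaminone is slow to hydrolyse. The fallback replaces the amide acetal by a Lewis-acid formylation; it sets out from 21 and comes back at 23, which cyclises to 24 under the CuI/buffer conditions of step 10. TBSOTf/2,6-lutidine (CH2Cl2, −78 °C) gives (1S)-6-(tert-butyldimethylsilyloxy)-3-chloro-4-[(3E,5E,7S)-5,7-dimethylnona-3,5-dien-1-yn-1-yl]-1-methyl-2-oxocyclohexa-3,5-dien-1-yl acetate F6. A Mukaiyama-type reaction with HC(OMe)3 and TMSOTf (CH2Cl2, −78 °C) puts the masked formyl group on C8a to give (1S)-3-chloro-5-(dimethoxymethyl)-4-[(3E,5E,7S)-5,7-dimethylnona-3,5-dien-1-yn-1-yl]-6-hydroxy-1-methyl-2-oxocyclohexa-3,5-dien-1-yl acetate F7, and dilute aqueous HCl/THF hydrolyses the acetal to 23.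

**Further compounds**

F1 | step 5 | (2Z)-2-chloro-3-methyl-5-(trimethylsilyl)pent-2-en-4-yn-1-ol | OC/C(Cl)=C(\C)C#C[Si](C)(C)C
F2 | step 5 | (2Z)-2-chloro-3-methyl-5-(trimethylsilyl)pent-2-en-4-ynal | O=C/C(Cl)=C(\C)C#C[Si](C)(C)C
F3 | step 5 | (2S,5R)-2-tert-butyl-5-[(2Z)-2-chloro-1-hydroxy-3-methyl-5-(trimethylsilyl)pent-2-en-4-yn-1-yl]-5-methyl-1,3-dioxolan-4-one (carbinol epimers) | C[C@]1(C(O)/C(Cl)=C(\C)C#C[Si](C)(C)C)O[C@H](C(C)(C)C)OC1=O
F4 | step 5 | (2S,5R)-2-tert-butyl-5-[(2Z)-2-chloro-3-methyl-5-(trimethylsilyl)pent-2-en-4-ynoyl]-5-methyl-1,3-dioxolan-4-one | C[C@]1(C(=O)/C(Cl)=C(\C)C#C[Si](C)(C)C)O[C@H](C(C)(C)C)OC1=O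
F5 | step 9 | methyl (2R,4Z,8E,10E,12S)-4-chloro-2-hydroxy-2,5,10,12-tetramethyl-3-oxotetradeca-4,8,10-trien-6-ynoate | C[C@](O)(C(=O)OC)C(=O)/C(Cl)=C(\C)C#C/C=C/C(C)=C/[C@@H](C)CC
F6 | step 10 | (1S)-6-(tert-butyldimethylsilyloxy)-3-chloro-4-[(3E,5E,7S)-5,7-dimethylnona-3,5-dien-1-yn-1-yl]-1-methyl-2-oxocyclohexa-3,5-dien-1-yl acetate | ClC1=C(C#C/C=C/C(C)=C/[C@@H](C)CC)C=C(O[Si](C)(C)C(C)(C)C)[C@](C)(OC(C)=O)C1=O
F7 | step 10 | (1S)-3-chloro-5-(dimethoxymethyl)-4-[(3E,5E,7S)-5,7-dimethylnona-3,5-dien-1-yn-1-yl]-6-hydroxy-1-methyl-2-oxocyclohexa-3,5-dien-1-yl acetate | COC(OC)C1=C(O)[C@](C)(OC(C)=O)C(=O)C(Cl)=C1C#C/C=C/C(C)=C/[C@@H](C)CC
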